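**Retrosynthetic overview**

1. Ring positions follow the target's name: O1, C2 (CH2), C3 (quaternary, OAc and benzyl), C4 (CH–CH2OH), C5 (CH–aryl). Endgame: ArO–Bn hydrogenolysis; C3–OAc from C3–C(O)CH3 by Baeyer–Villiger oxidation (retention); C4–CH2OH from C4–CH=CH2 by ozonolysis/reduction.
2. Key disconnection: O1–C2 and C3–C4 are formed together in a palladium-catalysed formal [3+2] union of an α-benzyl methyl vinyl ketone (C2=C3) with an enantiopure 2-aryl-3-vinyloxirane (O1–C5–C4). The oxolane is the only ring made, and it is made in this step.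
3. Enabling feature: in the oxolane, C2 is an unsubstituted CH2 between O1 and a C3 whose acetoxy group is the Baeyer–Villiger image of an acetyl group, so C2=C3 can be the β/α carbons of an enone (O1 adds to C2, C3 becomes an enolate). C4 carries a CH2OH that is the oxidative image of a vinyl group and adjoins the O-bearing benzylic C5, so O1–C5–C4 can be the alkoxide/η3-allyl zwitterion of a vinyloxirane.
4. Stereochemistry: C5 is set by Shi epoxidation; C4 and the quaternary C3 are relayed from C5 in the ring closure.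
5. Fragments: the oxirane from 3,4-dimethoxycinnamaldehyde (Wittig, epoxidation); the enone from zingerone (O-benzylation, α-methylenation).

Key step: step 5

**Route**

Step 1
Reactants: 1 (2E)-3-(3,4-dimethoxyphenyl)prop-2-enal
Product: 2 4-[(1E)-buta-1,3-dien-1-yl]-1,2-dimethoxybenzene
Conditions: Ph3PCH3Br, KOtBu, THF, 0 °C → rt
Reagents that add atoms: methyltriphenylphosphonium bromide, C[P+](c1ccccc1)(c1ccccc1)c1ccccc1.[Br-]
Why: Wittig methylenation of the enal with the non-stabilised ylide, which leaves the (E) double bond untouched.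

Step 2
Reactants: 2 4-[(1E)-buta-1,3-dien-1-yl]-1,2-dimethoxybenzene
Product: 3 (2R,3R)-2-(3,4-dimethoxyphenyl)-3-ethenyloxirane
Conditions: 1,2:4,5-di-O-isopropylidene-β-D-erythro-2,3-hexodiulo-2,6-pyranose (D-fructose-derived ketone, 30 mol%), Oxone (2KHSO5·KHSO4·K2SO4), K2CO3, Bu4NHSO4 (cat.), MeCN–CH2(OMe)2 / aq. Na2B4O7–Na2EDTA buffer (pH 10.5), −10 → 0 °C
Reagents that add atoms: potassium peroxymonosulfate (active component of Oxone), [K+].[O-]S(=O)(=O)OO
Why: Shi asymmetric epoxidation; the electrophilic chiral dioxirane, slow with terminal alkenes, should take the aryl-conjugated trans double bond through a spiro transition state and give the (R,R) oxirane, whose benzylic carbon becomes C5 of the target.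

Step 3
Reactants: 4 4-(4-hydroxy-3-methoxyphenyl)butan-2-one (zingerone)
Product: 5 4-[4-(benzyloxy)-3-methoxyphenyl]butan-2-one
Conditions: BnBr, K2CO3, DMF, rt
Reagents that add atoms: benzyl bromide, BrCc1ccccc1
Why: Williamson ether synthesis on the phenoxide; the benzyl ether should survive palladium, ozone and peracid and leaves by neutral hydrogenolysis at the end.

Step 4
Reactants: 5 4-[4-(benzyloxy)-3-methoxyphenyl]butan-2-one
Product: 7 3-{[4-(benzyloxy)-3-methoxyphenyl]methyl}but-3-en-2-one, via Mannich base 6 (not isolated)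
Conditions: (CH2O)n, iPr2NH2+ CF3CO2− (1 equiv), CF3CO2H (10 mol%), THF, reflux
Reagents that add atoms: formaldehyde (as paraformaldehyde), C=O
Why: Direct α-methylenation (Mannich reaction, then β-elimination of the amine); under acid the more substituted enol of the methyl ketone reacts, so the methylene should enter at C3 of the butanone and not at the methyl group.

Step 5
Reactants: 3 (2R,3R)-2-(3,4-dimethoxyphenyl)-3-ethenyloxirane; 7 3-{[4-(benzyloxy)-3-methoxyphenyl]methyl}but-3-en-2-one
Product: 8 1-[(3S,4S,5S)-3-{[4-(benzyloxy)-3-methoxyphenyl]methyl}-5-(3,4-dimethoxyphenyl)-4-ethenyloxolan-3-yl]ethan-1-one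
Conditions: Pd2(dba)3·CHCl3 (2.5 mol%), 1,2-bis(diphenylphosphino)ethane (6 mol%), THF, 0 °C → rt; 3 added slowly to 7 (1.5 equiv)
Reagents that add atoms: none
Why: Proposed new method: zerovalent palladium should ionise the allylic C–O bond of 3 to a zwitterionic η3-allylpalladium alkoxide (benzylic C–O bond untouched), the alkoxide should add to the CH2 terminus of enone 7 (oxa-Michael, new O1–C2 bond) and the resulting ketone enolate should attack the near allyl terminus anti to palladium (new C3–C4 bond) with release of the catalyst; the closest known reaction type is the palladium-catalysed formal [3+2] cycloaddition of vinyloxiranes and vinylethylene carbonates with doubly activated alkenes (and of 2-vinylaziridines with vinyl ketones), extended here to a mono-activated α-branched enone. The oxolane closes by a 5-exo attack on the allyl terminus; closure at the far terminus (seven-membered ring) or O-allylation of the enolate should not compete. C5 keeps the configuration bought in step 2; C4 is set under Curtin–Hammett conditions, because η3–η1–η3 isomerisation equilibrates the allyl faces and the closure that places the allyl unit trans to the C5 aryl group should be preferred. The quaternary C3 is set in the same closure: the flat enolate terminus C(O−)CH3 is held in the plane of the nucleophile and should turn away from the allyl fragment, whereas the benzyl CH2 can sit over it with only hydrogens pointing inward, which places benzyl cis and acetyl trans to the new vinyl group. The step needs capture of the zwitterion by the enone to outrun its known isomerisation to a ketone or dienol (helped by excess 7, the chelating diphosphine and slow addition of 3) and facial selectivity at C3, which rests on the steric argument above and is the main uncertainty.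

Step 6
Reactants: 8 1-[(3S,4S,5S)-3-{[4-(benzyloxy)-3-methoxyphenyl]methyl}-5-(3,4-dimethoxyphenyl)-4-ethenyloxolan-3-yl]ethan-1-one
Product: 10 1-[(3S,4R,5S)-3-{[4-(benzyloxy)-3-methoxyphenyl]methyl}-5-(3,4-dimethoxyphenyl)-4-(hydroxymethyl)oxolan-3-yl]ethan-1-one, via aldehyde 9 (not isolated)
Conditions: O3, CH2Cl2–MeOH (3:1), NaHCO3, Sudan Red 7B (end-point indicator), −78 °C; then NaBH4, −78 → −20 °C
Reagents that add atoms: ozone, [O-][O+]=O
Why: Ozonolysis of the only C=C bond with hydride work-up in the same pot; at low temperature the aldehyde should be reduced far faster than the neopentyl-type methyl ketone, and because it is never isolated C4 should not epimerise and the β-alkoxy aldehyde should not eliminate.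

Step 7
Reactants: 10 1-[(3S,4R,5S)-3-{[4-(benzyloxy)-3-methoxyphenyl]methyl}-5-(3,4-dimethoxyphenyl)-4-(hydroxymethyl)oxolan-3-yl]ethan-1-one
Product: 11 (3S,4R,5S)-3-{[4-(benzyloxy)-3-methoxyphenyl]methyl}-5-(3,4-dimethoxyphenyl)-4-(hydroxymethyl)oxolan-3-yl acetate
Conditions: mCPBA (3 equiv), NaHCO3, CH2Cl2, 0 °C → rt
Reagents that add atoms: 3-chloroperoxybenzoic acid, OOC(=O)c1cccc(Cl)c1
Why: Baeyer–Villiger oxidation; the fully substituted C3 should migrate in preference to methyl and with retention, turning the acetyl group directly into the tertiary acetate, and the trans CH2OH cannot tie up the ketone as a hemiketal.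

Step 8
Reactants: 11 (3S,4R,5S)-3-{[4-(benzyloxy)-3-methoxyphenyl]methyl}-5-(3,4-dimethoxyphenyl)-4-(hydroxymethyl)oxolan-3-yl acetate
Product: 12 (3S,4R,5S)-5-(3,4-dimethoxyphenyl)-3-[(4-hydroxy-3-methoxyphenyl)methyl]-4-(hydroxymethyl)oxolan-3-yl acetate
Conditions: H2 (1 atm), 10% Pd/C, EtOAc, rt
Reagents that add atoms: none
Why: Hydrogenolysis of the aryl benzyl ether under neutral conditions, which should leave the tertiary acetate, the primary alcohol and the more slowly cleaved benzylic ring ether intact.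

**Compound list**

1 | (2E)-3-(3,4-dimethoxyphenyl)prop-2-enal | COc1ccc(/C=C/C=O)cc1OC | starting material
2 | 4-[(1E)-buta-1,3-dien-1-yl]-1,2-dimethoxybenzene | C=C/C=C/c1ccc(OC)c(OC)c1 | intermediate
3 | (2R,3R)-2-(3,4-dimethoxyphenyl)-3-ethenyloxirane (trans) | C=C[C@H]1O[C@@H]1c1ccc(OC)c(OC)c1 | intermediate
4 | 4-(4-hydroxy-3-methoxyphenyl)butan-2-one (zingerone) | CC(=O)CCc1ccc(O)c(OC)c1 | starting material
5 | 4-[4-(benzyloxy)-3-methoxyphenyl]butan-2-one | CC(=O)CCc1ccc(OCc2ccccc2)c(OC)c1 | intermediate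
6 | 3-{[4-(benzyloxy)-3-methoxyphenyl]methyl}-4-[di(propan-2-yl)amino]butan-2-one (racemic Mannich base) | CC(=O)C(CN(C(C)C)C(C)C)Cc1ccc(OCc2ccccc2)c(OC)c1 | intermediate (not isolated)
7 | 3-{[4-(benzyloxy)-3-methoxyphenyl]methyl}but-3-en-2-one | CC(=O)C(=C)Cc1ccc(OCc2ccccc2)c(OC)c1 | intermediate
8 | 1-[(3S,4S,5S)-3-{[4-(benzyloxy)-3-methoxyphenyl]methyl}-5-(3,4-dimethoxyphenyl)-4-ethenyloxolan-3-yl]ethan-1-one (aryl trans to vinyl, vinyl cis to benzyl) | COc1cc(C[C@@]2(C(C)=O)CO[C@H](c3ccc(OC)c(OC)c3)[C@H]2C=C)ccc1OCc1ccccc1 | intermediate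
9 | (2S,3S,4S)-4-acetyl-4-{[4-(benzyloxy)-3-methoxyphenyl]methyl}-2-(3,4-dimethoxyphenyl)oxolane-3-carbaldehyde | COc1cc(C[C@@]2(C(C)=O)CO[C@H](c3ccc(OC)c(OC)c3)[C@H]2C=O)ccc1OCc1ccccc1 | intermediate (not isolated)
10 | 1-[(3S,4R,5S)-3-{[4-(benzyloxy)-3-methoxyphenyl]methyl}-5-(3,4-dimethoxyphenyl)-4-(hydroxymethyl)oxolan-3-yl]ethan-1-one | COc1cc(C[C@@]2(C(C)=O)CO[C@H](c3ccc(OC)c(OC)c3)[C@H]2CO)ccc1OCc1ccccc1 | intermediate
11 | (3S,4R,5S)-3-{[4-(benzyloxy)-3-methoxyphenyl]methyl}-5-(3,4-dimethoxyphenyl)-4-(hydroxymethyl)oxolan-3-yl acetate | COc1cc(C[C@@]2(OC(C)=O)CO[C@H](c3ccc(OC)c(OC)c3)[C@H]2CO)ccc1OCc1ccccc1 | intermediate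
12 | (3S,4R,5S)-5-(3,4-dimethoxyphenyl)-3-[(4-hydroxy-3-methoxyphenyl)methyl]-4-(hydroxymethyl)oxolan-3-yl acetate | COc1cc(C[C@@]2(OC(C)=O)CO[C@H](c3ccc(OC)c(OC)c3)[C@H]2CO)ccc1O | target

**Step count and risks**

Total step count: 8. Longest linear sequence: 6 steps (steps 1, 2, 5, 6, 7, 8).

Steps most likely to fail:

1. Step 5 (Proposed new method). The zwitterionic allylpalladium alkoxide may isomerise by hydride shift faster than the mono-activated enone captures it, and the enolate may close on the allyl terminus with poor facial selectivity at the quaternary carbon. The fallback uses known chemistry, sets out from 3 and returns at 11; it makes O1–C2 and C3–C4 in separate steps and sets the quaternary centre by substrate-controlled epoxidation instead of by ring closure. Reductive opening of 3 with SmI2 (THF–MeOH, −78 °C) should give (1S,2E)-1-(3,4-dimethoxyphenyl)but-2-en-1-ol F1. O-Alkylation with propargyl bromide (NaH, THF, 0 °C → rt) gives the enyne 1,2-dimethoxy-4-[(1S,2E)-1-(prop-2-yn-1-yloxy)but-2-en-1-yl]benzene F2. Alder-ene cycloisomerisation (Pd(OAc)2, PPh3, benzene, 60 °C) should close the ring to the 1,4-diene (2S,3S)-2-(3,4-dimethoxyphenyl)-3-ethenyl-4-methylideneoxolane F3, with vinyl trans to aryl. mCPBA (NaHCO3, CH2Cl2, 0 °C) should epoxidise the more nucleophilic exocyclic methylene on the face anti to the neighbouring vinyl group, giving (3R,6S,7R)-6-(3,4-dimethoxyphenyl)-7-ethenyl-1,5-dioxaspiro[2.4]heptane F4. 4-(Benzyloxy)-3-methoxyphenylmagnesium bromide with CuI (10 mol%, THF, −30 °C) opens the oxirane at its CH2 to the tertiary alcohol (3S,4R,5S)-3-{[4-(benzyloxy)-3-methoxyphenyl]methyl}-5-(3,4-dimethoxyphenyl)-4-ethenyloxolan-3-ol F5. Acetylation (Ac2O, DMAP, Et3N, CH2Cl2, 40 °C) gives (3S,4R,5S)-3-{[4-(benzyloxy)-3-methoxyphenyl]methyl}-5-(3,4-dimethoxyphenyl)-4-ethenyloxolan-3-yl acetate F6. Ozonolysis with NaBH4 work-up as in step 6 then gives 11.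

2. Step 7. Migration at the hindered ketone may be slow enough for the peracid to attack the two electron-rich arenes, and once the acetate exists the free primary hydroxyl may take over the acetyl group by a 1,3-acyl shift. The fallback sets out from 10 and returns at 11; it masks the hydroxyl so that a stronger, buffered peracid can be used. Silylation (TBSCl, imidazole, DMF, rt) gives 1-[(3S,4R,5S)-3-{[4-(benzyloxy)-3-methoxyphenyl]methyl}-4-({[tert-butyl(dimethyl)silyl]oxy}methyl)-5-(3,4-dimethoxyphenyl)oxolan-3-yl]ethan-1-one F7. Baeyer–Villiger oxidation with trifluoroperacetic acid made from (CF3CO)2O and urea·H2O2 (Na2HPO4, CH2Cl2, 0 °C) gives (3S,4R,5S)-3-{[4-(benzyloxy)-3-methoxyphenyl]methyl}-4-({[tert-butyl(dimethyl)silyl]oxy}methyl)-5-(3,4-dimethoxyphenyl)oxolan-3-yl acetate F8. Desilylation with HF·pyridine (THF–pyridine, 0 °C) gives 11.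

3. Step 2. The electron-rich aryl oxirane may be opened hydrolytically in the aqueous oxidation medium, and the dioxirane may attack the terminal double bond as well. The fallback sets out from 1 and returns at 3; the oxirane is installed on an allylic alcohol under anhydrous conditions before the vinyl group exists. Luche reduction (NaBH4, CeCl3·7H2O, MeOH, 0 °C) gives (2E)-3-(3,4-dimethoxyphenyl)prop-2-en-1-ol F9. Sharpless asymmetric epoxidation (Ti(OiPr)4, D-(−)-diisopropyl tartrate, tBuOOH, 4 Å molecular sieves, CH2Cl2, −20 °C) gives [(2R,3R)-3-(3,4-dimethoxyphenyl)oxiran-2-yl]methanol F10. Parikh–Doering oxidation (SO3·pyridine, DMSO, iPr2NEt, CH2Cl2, 0 °C) gives (2S,3R)-3-(3,4-dimethoxyphenyl)oxirane-2-carbaldehyde F11. Wittig methylenation (Ph3PCH3Br, KOtBu, THF, −78 → 0 °C) of the crude aldehyde gives 3.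

**Further compounds**

F1 | step 5 | (1S,2E)-1-(3,4-dimethoxyphenyl)but-2-en-1-ol | C/C=C/[C@H](O)c1ccc(OC)c(OC)c1
F2 | step 5 | 1,2-dimethoxy-4-[(1S,2E)-1-(prop-2-yn-1-yloxy)but-2-en-1-yl]benzene | C/C=C/[C@H](OCC#C)c1ccc(OC)c(OC)c1
F3 | step 5 | (2S,3S)-2-(3,4-dimethoxyphenyl)-3-ethenyl-4-methylideneoxolane | C=C1CO[C@H](c2ccc(OC)c(OC)c2)[C@H]1C=C
F4 | step 5 | (3R,6S,7R)-6-(3,4-dimethoxyphenyl)-7-ethenyl-1,5-dioxaspiro[2.4]heptane | C1O[C@@]12CO[C@H](c3ccc(OC)c(OC)c3)[C@H]2C=C
F5 | step 5 | (3S,4R,5S)-3-{[4-(benzyloxy)-3-methoxyphenyl]methyl}-5-(3,4-dimethoxyphenyl)-4-ethenyloxolan-3-ol | COc1cc(C[C@@]2(O)CO[C@H](c3ccc(OC)c(OC)c3)[C@H]2C=C)ccc1OCc1ccccc1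
F6 | step 5 | (3S,4R,5S)-3-{[4-(benzyloxy)-3-methoxyphenyl]methyl}-5-(3,4-dimethoxyphenyl)-4-ethenyloxolan-3-yl acetate | COc1cc(C[C@@]2(OC(C)=O)CO[C@H](c3ccc(OC)c(OC)c3)[C@H]2C=C)ccc1OCc1ccccc1
F7 | step 7 | 1-[(3S,4R,5S)-3-{[4-(benzyloxy)-3-methoxyphenyl]methyl}-4-({[tert-butyl(dimethyl)silyl]oxy}methyl)-5-(3,4-dimethoxyphenyl)oxolan-3-yl]ethan-1-one | COc1cc(C[C@@]2(C(C)=O)CO[C@H](c3ccc(OC)c(OC)c3)[C@H]2CO[Si](C)(C)C(C)(C)C)ccc1OCc1ccccc1
F8 | step 7 | (3S,4R,5S)-3-{[4-(benzyloxy)-3-methoxyphenyl]methyl}-4-({[tert-butyl(dimethyl)silyl]oxy}methyl)-5-(3,4-dimethoxyphenyl)oxolan-3-yl acetate | COc1cc(C[C@@]2(OC(C)=O)CO[C@H](c3ccc(OC)c(OC)c3)[C@H]2CO[Si](C)(C)C(C)(C)C)ccc1OCc1ccccc1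
F9 | step 2 | (2E)-3-(3,4-dimethoxyphenyl)prop-2-en-1-ol | COc1ccc(/C=C/CO)cc1OC
F10 | step 2 | [(2R,3R)-3-(3,4-dimethoxyphenyl)oxiran-2-yl]methanol | OC[C@H]1O[C@@H]1c1ccc(OC)c(OC)c1
F11 | step 2 | (2S,3R)-3-(3,4-dimethoxyphenyl)oxirane-2-carbaldehyde | O=C[C@H]1O[C@@H]1c1ccc(OC)c(OC)c1
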